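**Strategy.** Cembrane numbering is used (C1–C14 carbocycle, C15 on C1, C16 = ring OCH2, C17 = CH2OAc carbon). The 2,5-dihydrofuran is cut at O–C2 and C15–C16, so a one-carbon CH2–O unit is stitched in late. One palladium catalyst couples (tributylstannyl)methanol with the C15–I bond of a 14-membered (Z)-α-iodo-alkylidene ester and then ionises the C2 carbonate; the new hydroxyl closes on C2 with net retention. The step exploits C2 being allylic to both C1=C15 and C3=C4, and the cis placement of C15–I and C2. The macrocycle comes from farnesyl acetate by Shi epoxidation, asymmetric alkynylation and B-alkyl Suzuki ring closure; C17 is carried as an ester.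

Key step: step 11

Assumption: (R,R)-ProPhenol is taken to deliver the alkynyl group to the aldehyde face that gives the (4S)-carbinol 9; if the facial sense is the opposite, the (S,S)-ligand is used and nothing else changes.

**Step 1**
Reactants: 1 (2E,6E)-farnesyl acetate
Product: 2 (2E,6E,10E)-12-hydroxyfarnesyl acetate
Conditions: SeO2 (0.3 equiv), t-BuOOH (3 equiv), salicylic acid (0.1 equiv), CH2Cl2, 0 °C → rt
Reagents that add atoms: tert-butyl hydroperoxide, CC(C)(C)OO
Why: SeO2/t-BuOOH allylic oxidation (ene reaction, then [2,3]-sigmatropic shift) should hydroxylate the (E)-methyl of the terminal, most electron-rich alkene, the C2=C3 alkene being deactivated by the allylic acetate.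

**Step 2**
Reactants: 2 (2E,6E,10E)-12-hydroxyfarnesyl acetate
Product: 3 (2E,6E,10E)-12-oxofarnesyl acetate
Conditions: MnO2 (15 equiv), CH2Cl2, rt
Reagents that add atoms: none
Why: MnO2 oxidation is specific for the allylic alcohol and should keep the E geometry of the enal.

**Step 3**
Reactants: 3 (2E,6E,10E)-12-oxofarnesyl acetate
Product: 4 (6S,7S)-6,7-epoxy-12-oxofarnesyl acetate
Conditions: L-fructose-derived Shi ketone (0.3 equiv), Oxone (2KHSO5·KHSO4·K2SO4), K2CO3, n-Bu4NHSO4 (cat.), Na2B4O7/Na2EDTA buffer (pH 10.5), MeCN/dimethoxymethane, 0 °C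
Reagents that add atoms: potassium peroxymonosulfate (active salt of Oxone), [K+].[O-]S(=O)(=O)OO
Why: In this Shi asymmetric epoxidation (chiral dioxirane, spiro transition state) only C6=C7 is electron-rich, since C2=C3 is deactivated by the allylic acetate and C10=C11 by conjugation to the aldehyde, and the L-configured ketone should give the (6S,7S)-epoxide because the D-ketone gives R,R epoxides from E-trisubstituted alkenes.

**Step 4**
Reactants: 4 (6S,7S)-6,7-epoxy-12-oxofarnesyl acetate
Product: 5 epoxy diene acetate (terminal 1,3-diene)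
Conditions: Ph3PCH3Br (1.1 equiv), KN(SiMe3)2 (1.05 equiv), THF, −78 → 0 °C
Reagents that add atoms: methyltriphenylphosphonium bromide, C[P+](c1ccccc1)(c1ccccc1)c1ccccc1.[Br-]
Why: Wittig methylenation of the aldehyde is much faster than attack of the ylide on the acetate or the epoxide at low temperature and should leave the E-trisubstituted alkene untouched.

**Step 5**
Reactants: 5 epoxy diene acetate
Product: 6 epoxy trienol
Conditions: K2CO3 (0.2 equiv), MeOH, 0 °C → rt
Reagents that add atoms: none
Why: Base-catalysed methanolysis (transesterification) removes the acetate without touching the trisubstituted epoxide or the diene.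

**Step 6**
Reactants: 6 epoxy trienol
Product: 7 epoxy trienal
Conditions: MnO2 (15 equiv), CH2Cl2, rt
Reagents that add atoms: none
Why: MnO2 oxidation of the primary allylic alcohol should give the (2E)-enal without isomerisation.

**Step 7**
Reactants: 7 epoxy trienal; 8 methyl propiolate
Product: 9 (4S)-γ-hydroxy ynoate
Conditions: (R,R)-ProPhenol [2,6-bis{[(R)-2-(hydroxydiphenylmethyl)pyrrolidin-1-yl]methyl}-4-methylphenol] (10 mol %), Me2Zn (3 equiv), Ph3P=O (20 mol %), toluene, 4 °C
Reagents that add atoms: none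
Why: In this dinuclear zinc–ProPhenol asymmetric alkynylation, a reaction developed for enals and propiolates, the ligand controls which aldehyde face receives the alkynylzinc and so sets the new C4 (future C2) stereocenter as S, while Me2Zn leaves epoxide, diene and ester alone.

**Step 8**
Reactants: 9 (4S)-γ-hydroxy ynoate
Product: 10 (2E)-2,3-diiodo enoate
Conditions: I2 (1.2 equiv), n-Bu4NI (0.3 equiv), CH2Cl2, 0 °C → rt, dark
Reagents that add atoms: iodine, II
Why: This anti-1,2-diiodination of an alkynoate should proceed by conjugate attack of iodide at the β-carbon and iodination of the allenoate at the α-carbon on the side away from the first iodine (hence E, ester trans to the carbinol carbon), while triiodide adds only reversibly to the alkenes and diene and is too weak a Lewis acid to open the epoxide.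

**Step 9**
Reactants: 10 (2E)-2,3-diiodo enoate
Product: 12 macrocyclic (Z)-α-iodo-alkylidene ester alcohol, via alkyl-9-BBN adduct 11 (not isolated)
Conditions: 9-BBN (2.2 equiv), THF, 0 °C → rt; then slow addition to PdCl2(dppf) (15 mol %; dppf = 1,1'-bis(diphenylphosphino)ferrocene), AsPh3 (30 mol %), Cs2CO3 (4 equiv), DMF/THF/H2O, 45 °C, 1 mM
Reagents that add atoms: none
Why: 9-BBN should add only to the terminal CH2 of the 1,3-diene (anti-Markovnikov hydroboration), and the intramolecular B-alkyl Suzuki–Miyaura coupling under high dilution should engage the β-C–I bond, which as a vinylogous acyl iodide undergoes oxidative addition faster than the α-C–I bond, with retention so that the remaining iodine stays cis to C2.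

**Step 10**
Reactants: 12 macrocyclic (Z)-α-iodo-alkylidene ester alcohol
Product: 13 C2 methyl carbonate
Conditions: ClCO2Me (3 equiv), pyridine, DMAP (cat.), CH2Cl2, 0 °C
Reagents that add atoms: methyl chloroformate, COC(Cl)=O
Why: O-acylation of the secondary allylic alcohol with a chloroformate installs the leaving group for the key step without touching the C2 configuration.

**Step 11**
Reactants: 13 C2 methyl carbonate; 14 (tributylstannyl)methanol
Product: 16 dihydrofuran methyl ester, via hydroxymethyl ester 15 (not isolated)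
Conditions: Pd(PPh3)4 (10 mol %), 1,4-dioxane (degassed), 25 °C then 70 °C
Reagents that add atoms: none
Why: Zerovalent palladium should insert into the activated C15–I bond and the alkenylpalladium iodide is transmetallated by (tributylstannyl)methanol (Migita–Kosugi–Stille hydroxymethylation, retention of alkene geometry) to give 15 with the new CH2OH cis to C2; the same catalyst then ionises the C2 methyl carbonate (loss of CO2 and methoxide, which deprotonates the alcohol) to an η3-allyl complex over C2–C3–C4, and the alkoxide attacks C2 anti to palladium (intramolecular Tsuji–Trost allylic etherification). The closest known reaction types are the Stille coupling of alkenyl iodides with Bu3SnCH2OH and the palladium-catalysed cyclisation of hydroxy allylic carbonates to 2-alkenyl-2,5-dihydrofurans. The five-membered ring closes by attack of O on the allyl terminus C2 with the rest of the allyl unit outside the new ring (5-exo mode), whereas attack at C4 would need a seven-membered ring. The C2 stereocenter is substrate-controlled: ionisation and attack each go with inversion, so the S configuration set in step 7 is returned as 2S. The step needs the cis relation of C15 and C2 across C1=C15, which is fixed by the anti-diiodination of step 8 and kept in step 9, and it tolerates either order of the two palladium events, because a stannylmethyl ether formed first at C2 would close by intramolecular Stille coupling to the same product.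

**Step 12**
Reactants: 16 dihydrofuran methyl ester
Product: 17 C17 allylic alcohol
Conditions: i-Bu2AlH (2.5 equiv), CH2Cl2, −78 °C; Rochelle salt work-up
Reagents that add atoms: none
Why: 1,2-Reduction of the conjugated ester with DIBAL-H at low temperature should give the allylic alcohol without opening the trisubstituted epoxide or the allylic ether.

**Step 13**
Reactants: 17 C17 allylic alcohol
Product: 18 target acetate
Conditions: Ac2O (2 equiv), pyridine, DMAP (cat.), CH2Cl2, 0 °C → rt
Reagents that add atoms: acetic anhydride, CC(=O)OC(C)=O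
Why: DMAP-catalysed acetylation of the primary alcohol completes the target under conditions that leave all other groups unchanged.

**Compound list**

1 | (2E,6E)-farnesyl acetate [(2E,6E)-3,7,11-trimethyldodeca-2,6,10-trien-1-yl acetate] | CC(C)=CCC/C(C)=C/CC/C(C)=C/COC(C)=O | starting material
2 | (2E,6E,10E)-12-hydroxy-3,7,11-trimethyldodeca-2,6,10-trien-1-yl acetate | OC/C(C)=C/CC/C(C)=C/CC/C(C)=C/COC(C)=O | intermediate
3 | (2E,6E,10E)-3,7,11-trimethyl-12-oxododeca-2,6,10-trien-1-yl acetate | O=C/C(C)=C/CC/C(C)=C/CC/C(C)=C/COC(C)=O | intermediate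
4 | (2E,6S,7S,10E)-6,7-epoxy-3,7,11-trimethyl-12-oxododeca-2,10-dien-1-yl acetate | O=C/C(C)=C/CC[C@]1(C)O[C@H]1CC/C(C)=C/COC(C)=O | intermediate
5 | (2E,6S,7S,10E)-6,7-epoxy-3,7,11-trimethyltrideca-2,10,12-trien-1-yl acetate | C=C/C(C)=C/CC[C@]1(C)O[C@H]1CC/C(C)=C/COC(C)=O | intermediate
6 | (2E,6S,7S,10E)-6,7-epoxy-3,7,11-trimethyltrideca-2,10,12-trien-1-ol | C=C/C(C)=C/CC[C@]1(C)O[C@H]1CC/C(C)=C/CO | intermediate
7 | (2E,6S,7S,10E)-6,7-epoxy-3,7,11-trimethyltrideca-2,10,12-trienal | C=C/C(C)=C/CC[C@]1(C)O[C@H]1CC/C(C)=C/C=O | intermediate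
8 | methyl propiolate | C#CC(=O)OC | starting material
9 | methyl (4S,5E,9S,10S,13E)-9,10-epoxy-4-hydroxy-6,10,14-trimethylhexadeca-5,13,15-trien-2-ynoate | C=C/C(C)=C/CC[C@]1(C)O[C@H]1CC/C(C)=C/[C@H](O)C#CC(=O)OC | intermediate
10 | methyl (2E,4S,5E,9S,10S,13E)-9,10-epoxy-4-hydroxy-2,3-diiodo-6,10,14-trimethylhexadeca-2,5,13,15-tetraenoate | C=C/C(C)=C/CC[C@]1(C)O[C@H]1CC/C(C)=C/[C@H](O)/C(I)=C(I)/C(=O)OC | intermediate
11 | methyl (2E,4S,5E,9S,10S,13E)-16-(9-borabicyclo[3.3.1]nonan-9-yl)-9,10-epoxy-4-hydroxy-2,3-diiodo-6,10,14-trimethylhexadeca-2,5,13-trienoate | C1CCC2CCCC1B2CC/C(C)=C/CC[C@]3(C)O[C@H]3CC/C(C)=C/[C@H](O)/C(I)=C(I)/C(=O)OC | intermediate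
12 | methyl (2Z)-2-[(2S,3E,7S,8S,11E)-7,8-epoxy-2-hydroxy-4,8,12-trimethylcyclotetradeca-3,11-dien-1-ylidene]-2-iodoacetate | COC(=O)/C(I)=C1\CC/C(C)=C/CC[C@]2(C)O[C@H]2CC/C(C)=C/[C@@H]1O | intermediate
13 | methyl (2Z)-2-[(2S,3E,7S,8S,11E)-7,8-epoxy-2-(methoxycarbonyloxy)-4,8,12-trimethylcyclotetradeca-3,11-dien-1-ylidene]-2-iodoacetate | COC(=O)/C(I)=C1\CC/C(C)=C/CC[C@]2(C)O[C@H]2CC/C(C)=C/[C@@H]1OC(=O)OC | intermediate
14 | (tributylstannyl)methanol | CCCC[Sn](CO)(CCCC)CCCC | starting material
15 | methyl (2E)-2-[(2S,3E,7S,8S,11E)-7,8-epoxy-2-(methoxycarbonyloxy)-4,8,12-trimethylcyclotetradeca-3,11-dien-1-ylidene]-3-hydroxypropanoate | COC(=O)/C(CO)=C1\CC/C(C)=C/CC[C@]2(C)O[C@H]2CC/C(C)=C/[C@@H]1OC(=O)OC | intermediate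
16 | methyl (2S,3E,7S,8S,11E)-7,8:2,16-diepoxycembra-1(15),3,11-trien-17-oate (target skeleton with CO2Me in place of CH2OAc) | COC(=O)C1=C2CC/C(C)=C/CC[C@]3(C)O[C@H]3CC/C(C)=C/[C@@H]2OC1 | intermediate
17 | (2S,3E,7S,8S,11E)-7,8:2,16-diepoxycembra-1(15),3,11-trien-17-ol | OCC1=C2CC/C(C)=C/CC[C@]3(C)O[C@H]3CC/C(C)=C/[C@@H]2OC1 | intermediate
18 | (2S,3E,7S,8S,11E)-7,8:2,16-diepoxycembra-1(15),3,11-trien-17-yl acetate | CC(=O)OCC1=C2CC/C(C)=C/CC[C@]3(C)O[C@H]3CC/C(C)=C/[C@@H]2OC1 | target

**Step count and risks**

Total steps: 13. Longest linear sequence: 13 steps (1 → 18).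

Most likely to fail:

Step 11. The η3-allyl intermediate may be diverted (β-hydride elimination to a triene, or capture by methoxide) before the slow tin-to-palladium transfer of the hydroxymethyl group, or the C–I bond may be reduced. Fallback, from 12 back to 16: the free alcohol 12, which has no ionisable group, is coupled with 14 (Pd(PPh3)4, dioxane, 80 °C) to give the diol F1. The ring is then closed by Mitsunobu cyclodehydration (PPh3, diisopropyl azodicarboxylate, THF, 0 °C), in which the primary allylic hydroxyl is activated and the C2 oxygen is the nucleophile. C2 is untouched, so the same 2S ether 16 should result.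

Step 8. Iodine may iodo-etherify or isomerise the electron-rich alkenes, or open the epoxide, faster than iodide adds to the ynoate. Fallback, from 9 back to 10: silylation (Et3SiCl, imidazole, DMF) gives the silyl ether F2. Syn addition of Me3Sn–SnMe3 with Pd(PPh3)4 in THF at 65 °C gives the (Z)-bis-stannane F3. Its known thermal Z → E isomerisation (toluene, 85 °C) gives the (E)-bis-stannane F4. Double iododestannylation (I2, CH2Cl2, 0 °C; C–Sn bonds react far faster than the alkenes) gives the diiodide silyl ether F5, and n-Bu4NF/AcOH returns 10.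

Step 9. Oxidative addition may occur at the α-C–I bond as well as the β-C–I bond, and intermolecular coupling may give oligomers. Fallback, from 9 by way of the (E)-bis-stannane F4, back to 16: bromodestannylation (N-bromosuccinimide, CH2Cl2, −20 °C) gives the (E)-dibromide silyl ether F6, and n-Bu4NF/AcOH gives the dibromo alcohol F7. α,β-Dibromo-enoates are known to cross-couple at the β-bromide first, so hydroboration and ring closure as in step 9 should give the macrocyclic α-bromo ester F8. ClCO2Me/pyridine gives its carbonate F9, which enters the domino of step 11 with 14 (80 °C) and rejoins the route at 16.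

**Further compounds**

F1 | step 11 | methyl (2E)-2-[(2S,3E,7S,8S,11E)-7,8-epoxy-2-hydroxy-4,8,12-trimethylcyclotetradeca-3,11-dien-1-ylidene]-3-hydroxypropanoate | COC(=O)/C(CO)=C1\CC/C(C)=C/CC[C@]2(C)O[C@H]2CC/C(C)=C/[C@@H]1O
F2 | step 8 | methyl (4S,5E,9S,10S,13E)-9,10-epoxy-6,10,14-trimethyl-4-(triethylsilyloxy)hexadeca-5,13,15-trien-2-ynoate | C=C/C(C)=C/CC[C@]1(C)O[C@H]1CC/C(C)=C/[C@H](O[Si](CC)(CC)CC)C#CC(=O)OC
F3 | step 8 | methyl (2Z,4S,5E,9S,10S,13E)-9,10-epoxy-6,10,14-trimethyl-4-(triethylsilyloxy)-2,3-bis(trimethylstannyl)hexadeca-2,5,13,15-tetraenoate | C=C/C(C)=C/CC[C@]1(C)O[C@H]1CC/C(C)=C/[C@H](O[Si](CC)(CC)CC)/C([Sn](C)(C)C)=C(/[Sn](C)(C)C)C(=O)OC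
F4 | step 8 | methyl (2E,4S,5E,9S,10S,13E)-9,10-epoxy-6,10,14-trimethyl-4-(triethylsilyloxy)-2,3-bis(trimethylstannyl)hexadeca-2,5,13,15-tetraenoate | C=C/C(C)=C/CC[C@]1(C)O[C@H]1CC/C(C)=C/[C@H](O[Si](CC)(CC)CC)/C([Sn](C)(C)C)=C(\[Sn](C)(C)C)C(=O)OC
F5 | step 8 | methyl (2E,4S,5E,9S,10S,13E)-9,10-epoxy-2,3-diiodo-6,10,14-trimethyl-4-(triethylsilyloxy)hexadeca-2,5,13,15-tetraenoate | C=C/C(C)=C/CC[C@]1(C)O[C@H]1CC/C(C)=C/[C@H](O[Si](CC)(CC)CC)/C(I)=C(I)/C(=O)OC
F6 | step 9 | methyl (2E,4S,5E,9S,10S,13E)-2,3-dibromo-9,10-epoxy-6,10,14-trimethyl-4-(triethylsilyloxy)hexadeca-2,5,13,15-tetraenoate | C=C/C(C)=C/CC[C@]1(C)O[C@H]1CC/C(C)=C/[C@H](O[Si](CC)(CC)CC)/C(Br)=C(Br)/C(=O)OC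
F7 | step 9 | methyl (2E,4S,5E,9S,10S,13E)-2,3-dibromo-9,10-epoxy-4-hydroxy-6,10,14-trimethylhexadeca-2,5,13,15-tetraenoate | C=C/C(C)=C/CC[C@]1(C)O[C@H]1CC/C(C)=C/[C@H](O)/C(Br)=C(Br)/C(=O)OC
F8 | step 9 | methyl (2Z)-2-bromo-2-[(2S,3E,7S,8S,11E)-7,8-epoxy-2-hydroxy-4,8,12-trimethylcyclotetradeca-3,11-dien-1-ylidene]acetate | COC(=O)/C(Br)=C1\CC/C(C)=C/CC[C@]2(C)O[C@H]2CC/C(C)=C/[C@@H]1O
F9 | step 9 | methyl (2Z)-2-bromo-2-[(2S,3E,7S,8S,11E)-7,8-epoxy-2-(methoxycarbonyloxy)-4,8,12-trimethylcyclotetradeca-3,11-dien-1-ylidene]acetate | COC(=O)/C(Br)=C1\CC/C(C)=C/CC[C@]2(C)O[C@H]2CC/C(C)=C/[C@@H]1OC(=O)OC
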